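C1 (quaternary, CH3), C2, C3, C4 (isopropyl carbinol) and C5 (ring-fusion CH) form the five-membered ring; C5, C6 (vanillate carbinol), C7, C8 (=CH2), C9 (free carbinol), C10 and C1 form the seven-membered ring; this numbering is used for every intermediate.
Cuts: the C6–O acyl bond (vanillic acid); C6–C7 (aldehyde plus allylsilane, closes the seven-membered ring); C8–C9 (C9 aldehyde plus a 2-(silylmethyl)vinyl Grignard reagent); C4–C5 (ring contraction of a 2-bromocyclohexanone in which C4 was bonded to C6); C1–C10 (conjugate allylation).
Enabling feature: C1 and C4 are 1,4-related through C2–C3 exactly as the methyl-bearing and carbinol carbons of terpinen-4-ol, and C6 is a single carbon hanging on C5, so the cyclopentane with its C6 appendage is the contraction product of the cyclohexanone C1–C2–C3–C4–C6–C5; C4 is fully substituted, so only the semibenzilic pathway is open.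
Forward order: chiral-pool six-membered ring, then the five-membered ring by contraction, then the seven-membered ring by C6–C7 closure, then esterification and desilylation.
Stereochemistry: C4 is bought with (S)-terpinen-4-ol; C1 by axial conjugate allylation trans to the C4 oxygen; C5 by inversion at the brominated carbon; C9 by CBS reduction (reagent control); C6 in the ring closure (tether from C1, formyl C=O eclipsing C5–H).

Key step: step 7

Assumption: (S)-(+)-terpinen-4-ol is taken as purchased in high enantiomeric purity, and its C4 configuration is carried unchanged into the target.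

Step 1
Reactants: 1 (S)-terpinen-4-ol
Product: 2 triethylsilyl ether of 1
Conditions: TESOTf, 2,6-lutidine, CH2Cl2, 0 °C to rt
Reagents that add atoms: triethylsilyl trifluoromethanesulfonate, CC[Si](CC)(CC)OS(=O)(=O)C(F)(F)F
Why: Silyl ether formation at a hindered tertiary alcohol needs the silyl triflate; the ether blocks chromate-ester formation at C4 in step 4 and α-ketol chemistry in step 7, and no stereocentre is touched.

Step 2
Reactants: 2 triethylsilyl ether
Product: 3 C1–C5 epoxide of 2 (either face)
Conditions: mCPBA, CH2Cl2, 0 °C
Reagents that add atoms: 3-chloroperoxybenzoic acid, O=C(OO)c1cccc(Cl)c1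
Why: Prilezhaev epoxidation of the only alkene, an electron-rich trisubstituted one; both epoxide faces are acceptable because C1 and C5 become sp2 again in steps 3 and 4.

Step 3
Reactants: 3 epoxide
Product: 6 tertiary allylic alcohol (C1–OH; C5=C6), via hydroxy selenide 4 (not isolated), via selenoxide 5 (not isolated)
Conditions: PhSeSePh, NaBH4, EtOH, rt to reflux; then THF, 30% aq. H2O2, 0 °C to rt
Reagents that add atoms: none
Why: Sharpless–Lauer epoxide-to-allylic-alcohol transposition: benzeneselenolate opens the epoxide by SN2 attack at the secondary carbon C5, and the selenoxide undergoes syn elimination, which can only run towards C6 because C1 carries no hydrogen.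

Step 4
Reactants: 6 tertiary allylic alcohol
Product: 7 (R)-6-isopropyl-3-methyl-6-(triethylsilyloxy)cyclohex-2-en-1-one (C6 ketone, C1=C5)
Conditions: pyridinium chlorochromate C5H5NH[CrO3Cl], CH2Cl2, rt
Reagents that add atoms: pyridinium chlorochromate, [O-][Cr](=O)(=O)Cl.c1cc[nH+]cc1
Why: Babler–Dauben oxidative transposition: the chromate ester of the tertiary allylic alcohol undergoes a [3,3] shift that delivers a chromium-bound oxygen to C6 and is then oxidised to the enone, the same change that turns 1-methyl-4,4-dialkylcyclohex-2-en-1-ols into 3-methyl-6,6-dialkylcyclohex-2-enones, so the carbonyl position is unambiguous.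

Step 5
Reactants: 7 enone; 8 allyltrimethylsilane
Product: 9 (3R,6R)-3-allyl-6-isopropyl-3-methyl-6-(triethylsilyloxy)cyclohexan-1-one
Conditions: TiCl4, CH2Cl2, −78 °C; then H2O
Reagents that add atoms: allyltrimethylsilane (8), C=CC[Si](C)(C)C
Why: Hosomi–Sakurai conjugate allylation of a β,β-disubstituted enone; in the half-chair with pseudo-equatorial isopropyl and pseudo-axial silyloxy at C4, the stereoelectronically preferred axial attack on C1 comes from the face opposite the silyloxy group, so allyl should end up trans and CH3 cis to the C4 oxygen (1,4-induction), and the bulky silyl ether should not chelate titanium.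

Step 6
Reactants: 9 allyl ketone
Product: 11 (2R,3R,6R)-3-allyl-2-bromo-6-isopropyl-3-methyl-6-(triethylsilyloxy)cyclohexan-1-one, via enol silane 10 (not isolated)
Conditions: LiN(iPr)2, Me3SiCl, THF, −78 to 0 °C; pentane filtration; then NBS, THF, −78 °C
Reagents that add atoms: N-bromosuccinimide, O=C1CCC(=O)N1Br
Why: C5 is the only enolisable position, so a single enol silane forms, and its α-bromination by NBS is faster than attack on the terminal alkene; axial attack anti to the pseudo-axial allyl group on C1 should place bromine trans to allyl, that is cis to CH3 and to the C4 silyloxy group.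

Step 7
Reactants: 11 α-bromo ketone
Product: 13 methyl (1R,2R,5R)-2-allyl-5-isopropyl-2-methyl-5-(triethylsilyloxy)cyclopentane-1-carboxylate, via methoxide adduct 12 (not isolated)
Conditions: NaOMe, MeOH/THF, 0 °C to rt
Reagents that add atoms: sodium methoxide, C[O-].[Na+]
Why: Methoxide adds reversibly to the C6 ketone, and in alkoxide 12 the C6–C4 bond, antiperiplanar to C5–Br, migrates to C5 with loss of bromide while C6 collapses to the methyl ester. This is a quasi-Favorskii (semibenzilic) rearrangement, the known course for an α-halo ketone without an α′-hydrogen. The five-membered ring C1–C2–C3–C4–C5 is closed by this 1,2-shift, a ring contraction through a three-centre transition state (formally 3-exo-tet at C5), not by an end-to-end cyclisation. The configuration at C5 is set by the bromide: C4 enters anti to it (inversion at C5, retention at C4), which puts the ester carbon C6 on the face the bromide held, cis to CH3 and silyloxy and trans to allyl and isopropyl, and this should also be the more stable epimer under methoxide. The step needs the shift to win over epoxy-ether formation, direct substitution, cyclopropanone-type Favorskii closure and elimination. The substrate secures this because C4 is fully substituted (no α′-enolate), C1 is quaternary (no β-hydrogen), bromide and silyloxy are cis-1,3 across the carbonyl so that the chair avoiding their syn-diaxial clash holds bromide equatorial and antiperiplanar to C6–C4, and C4 is a tertiary, oxygen-bearing carbon of high migratory aptitude.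

Step 8
Reactants: 13 allyl ester
Product: 15 C9 aldehyde (allyl shortened to CH2CHO), via secondary ozonide 14 (not isolated)
Conditions: O3, CH2Cl2, −78 °C; then PPh3, −78 °C to rt
Reagents that add atoms: ozone, [O-][O+]=O
Why: Ozonolysis with reductive work-up (Criegee mechanism) of the only alkene gives the C9 aldehyde; the ester and the silyl ether are inert to ozone at −78 °C.

Step 9
Reactants: 15 C9 aldehyde; 16 2-bromo-3-(trimethylsilyl)propene
Product: 18 C9 allylic alcohol (both C9 epimers), via alkenyl Grignard reagent 17 (not isolated)
Conditions: 16, Mg, THF, reflux; then 15, THF, −78 °C; aq. NH4Cl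
Reagents that add atoms: 2-bromo-3-(trimethylsilyl)propene (16, delivered as its Grignard reagent), C=C(Br)C[Si](C)(C)C
Why: 1,2-addition of an alkenyl Grignard reagent to the unhindered aldehyde forms C8–C9 and brings in the allylsilane, the C6 ester being shielded by its two fully substituted neighbours; 1,3-induction from C1 cannot be relied on, so both C9 epimers are carried into step 10, where the centre is erased.

Step 10
Reactants: 18 C9 allylic alcohol
Product: 19 C9 enone
Conditions: Dess–Martin periodinane, CH2Cl2, 0 °C to rt
Reagents that add atoms: none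
Why: Dess–Martin oxidation of the secondary allylic alcohol to the cross-conjugated enone under near-neutral conditions that spare the allylsilane and the silyl ether, converging both C9 epimers.

Step 11
Reactants: 19 C9 enone
Product: 20 (9S)-allylic alcohol
Conditions: (R)-2-methyl-CBS-oxazaborolidine (cat.), catecholborane, toluene, −78 °C
Reagents that add atoms: none
Why: Corey–Bakshi–Shibata reduction: the α-branched alkenyl group acts as the large and the C10 methylene as the small substituent, so the (R)-oxazaborolidine should deliver hydride to the face that gives the (S)-carbinol (the sense known for alkenyl and aryl alkyl ketones), and catecholborane at −78 °C leaves the ester and the allylsilane alone.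

Step 12
Reactants: 20 (9S)-allylic alcohol
Product: 21 C9 tert-butyldimethylsilyl ether
Conditions: TBSCl, imidazole, DMF, rt
Reagents that add atoms: tert-butyldimethylsilyl chloride, CC(C)(C)[Si](C)(C)Cl
Why: Silyl ether formation at the only free hydroxyl; the C9 oxygen is masked so that C6 alone is oxidised in step 14 and acylated in step 17.

Step 13
Reactants: 21 silyl-protected ester
Product: 22 C6 primary alcohol
Conditions: LiAlH4, Et2O, 0 °C to rt
Reagents that add atoms: none
Why: Hydride reduction of the hindered methyl ester to the neopentyl-type primary alcohol; the silyl ethers and the allylsilane are stable to LiAlH4 at this temperature.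

Step 14
Reactants: 22 C6 primary alcohol
Product: 23 C6 aldehyde
Conditions: Dess–Martin periodinane, CH2Cl2, 0 °C to rt
Reagents that add atoms: none
Why: Dess–Martin oxidation of the primary alcohol to the aldehyde without base, so that the C5 centre and the β-silyloxy group are not exposed to enolising conditions (epimerisation, β-elimination).

Step 15
Reactants: 23 C6 aldehyde
Product: 24 bicyclic alcohol (free 6-OH, 8-methylene, 9-OSi(tBu)Me2, 4-OSiEt3)
Conditions: BF3·OEt2, CH2Cl2, −78 °C
Reagents that add atoms: none
Why: Intramolecular Hosomi–Sakurai reaction (7-exo-trig at the aldehyde): the terminal alkene carbon of the allylsilane attacks the BF3-activated C6 aldehyde and becomes C7, and loss of silicon leaves the C8 exocyclic methylene; the formyl C=O should eclipse C5–H because both other C5 substituents are fully substituted carbons, and the tether from C1 reaches only the face on the C1 side, which gives H6 anti to H5 and the equatorial (6S) alcohol of the trans-fused ring system.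

Step 16
Reactants: 25 vanillic acid
Product: 27 4-(tert-butyldimethylsilyloxy)-3-methoxybenzoic acid, via bis-silyl vanillate 26 (not isolated)
Conditions: TBSCl (2.2 equiv), imidazole, DMF, rt; then AcOH/THF/H2O, rt
Reagents that add atoms: tert-butyldimethylsilyl chloride, CC(C)(C)[Si](C)(C)Cl
Why: Bis-silylation (silyl ester and aryl silyl ether) followed by selective hydrolysis of the far more labile silyl ester under mild aqueous acid leaves the phenol masked for the coupling.

Step 17
Reactants: 24 bicyclic alcohol; 27 protected vanillic acid
Product: 28 fully silylated target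
Conditions: DCC, DMAP (cat.), CH2Cl2, rt
Reagents that add atoms: 4-(tert-butyldimethylsilyloxy)-3-methoxybenzoic acid (27), COc1cc(C(=O)O)ccc1O[Si](C)(C)C(C)(C)C
Why: Steglich esterification of the single free (C6) hydroxyl with retention at C6; the phenol is masked, so the acid cannot acylate itself.

Step 18
Reactants: 28 fully silylated target
Product: 29 target, CNP0330487.1
Conditions: HF·pyridine, pyridine, THF, 0 °C to rt
Reagents that add atoms: none
Why: Fluoride-mediated cleavage of all three silyl ethers (tertiary Et3Si, secondary allylic tBuMe2Si, aryl tBuMe2Si) under buffered, weakly acidic conditions that leave the aryl ester, the allylic alcohol and the exocyclic alkene untouched.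

Compound list
1 | (S)-terpinen-4-ol, (S)-1-isopropyl-4-methylcyclohex-3-en-1-ol (C4 S) | CC1=CC[C@](O)(C(C)C)CC1 | starting material
2 | (S)-triethyl[(1-isopropyl-4-methylcyclohex-3-en-1-yl)oxy]silane | CC1=CC[C@](O[Si](CC)(CC)CC)(C(C)C)CC1 | intermediate
3 | C1–C5 epoxide of 2 (either epoxide face; C4 as in 2) | CC12OC1C[C@](O[Si](CC)(CC)CC)(C(C)C)CC2 | intermediate
4 | hydroxy selenide, formed in the flask: C1 tertiary alcohol, C5 phenylselanyl trans to it, C4 as in 2 | CC1(O)C([Se]c2ccccc2)C[C@](O[Si](CC)(CC)CC)(C(C)C)CC1 | intermediate
5 | selenoxide of 4, formed in the flask | CC1(O)C([Se](=O)c2ccccc2)C[C@](O[Si](CC)(CC)CC)(C(C)C)CC1 | intermediate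
6 | 4-isopropyl-1-methyl-4-(triethylsilyloxy)cyclohex-2-en-1-ol (either C1 configuration; C5=C6; C4 spatially as in 2) | CC1(O)C=C[C@](O[Si](CC)(CC)CC)(C(C)C)CC1 | intermediate
7 | (R)-6-isopropyl-3-methyl-6-(triethylsilyloxy)cyclohex-2-en-1-one (C6 ketone, C1=C5, C4 R) | CC1=CC(=O)[C@](O[Si](CC)(CC)CC)(C(C)C)CC1 | intermediate
8 | allyltrimethylsilane | C=CC[Si](C)(C)C | starting material
9 | (3R,6R)-3-allyl-6-isopropyl-3-methyl-6-(triethylsilyloxy)cyclohexan-1-one (C1 R, C4 R; allyl trans to the C4 oxygen) | O=C1C[C@@](C)(CC=C)CC[C@@]1(O[Si](CC)(CC)CC)C(C)C | intermediate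
10 | trimethylsilyl enol ether of 9 (C5=C6), formed in the flask | C[Si](C)(C)OC1=C[C@@](C)(CC=C)CC[C@@]1(O[Si](CC)(CC)CC)C(C)C | intermediate
11 | (2R,3R,6R)-3-allyl-2-bromo-6-isopropyl-3-methyl-6-(triethylsilyloxy)cyclohexan-1-one (C1 R, C4 R, C5 R; Br cis to CH3 and OSiEt3, trans to allyl) | Br[C@H]1C(=O)[C@](O[Si](CC)(CC)CC)(C(C)C)CC[C@]1(C)CC=C | intermediate
12 | sodium alkoxide of the C6 methyl hemiketal of 11 (either configuration at the hemiketal carbon), formed in the flask | Br[C@H]1C([O-])(OC)[C@](O[Si](CC)(CC)CC)(C(C)C)CC[C@]1(C)CC=C.[Na+] | intermediate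
13 | methyl (1R,2R,5R)-2-allyl-5-isopropyl-2-methyl-5-(triethylsilyloxy)cyclopentane-1-carboxylate (C1 R, C4 R, C5 R; CO2CH3 cis to CH3 and OSiEt3) | COC(=O)[C@@H]1[C@](C)(CC[C@@]1(O[Si](CC)(CC)CC)C(C)C)CC=C | intermediate
14 | secondary ozonide (1,2,4-trioxolane) of the allyl group of 13 (either configuration at the trioxolane carbon), formed in the flask | COC(=O)[C@@H]1[C@](C)(CC[C@@]1(O[Si](CC)(CC)CC)C(C)C)CC1OCOO1 | intermediate
15 | C9 aldehyde: 13 with allyl shortened to CH2CHO (C1 R, C4 R, C5 R) | COC(=O)[C@@H]1[C@](C)(CC[C@@]1(O[Si](CC)(CC)CC)C(C)C)CC=O | intermediate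
16 | 2-bromo-3-(trimethylsilyl)propene | C=C(Br)C[Si](C)(C)C | starting material
17 | [1-(trimethylsilylmethyl)vinyl]magnesium bromide, formed in the flask | C=C(C[Si](C)(C)C)[Mg]Br | intermediate
18 | C9 allylic alcohol, both C9 epimers: C10H2–C9H(OH)–C8(=CH2)–CH2SiMe3 side chain on C1 (C1 R, C4 R, C5 R) | COC(=O)[C@@H]1[C@](C)(CC[C@@]1(O[Si](CC)(CC)CC)C(C)C)CC(O)C(=C)C[Si](C)(C)C | intermediate
19 | C9 enone: C9 ketone conjugated with C8=CH2 bearing CH2SiMe3 (C1 R, C4 R, C5 R) | COC(=O)[C@@H]1[C@](C)(CC[C@@]1(O[Si](CC)(CC)CC)C(C)C)CC(=O)C(=C)C[Si](C)(C)C | intermediate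
20 | (9S)-allylic alcohol (C1 R, C4 R, C5 R, C9 S) | COC(=O)[C@@H]1[C@](C)(CC[C@@]1(O[Si](CC)(CC)CC)C(C)C)C[C@H](O)C(=C)C[Si](C)(C)C | intermediate
21 | C9 tert-butyldimethylsilyl ether of 20 | COC(=O)[C@@H]1[C@](C)(CC[C@@]1(O[Si](CC)(CC)CC)C(C)C)C[C@H](O[Si](C)(C)C(C)(C)C)C(=C)C[Si](C)(C)C | intermediate
22 | C6 primary alcohol: CH2OH on C5 in place of the ester of 21 (C1 R, C4 R, C5 S by CIP, C9 S; spatial arrangement unchanged) | OC[C@@H]1[C@](C)(CC[C@@]1(O[Si](CC)(CC)CC)C(C)C)C[C@H](O[Si](C)(C)C(C)(C)C)C(=C)C[Si](C)(C)C | intermediate
23 | C6 aldehyde (C1 R, C4 R, C5 R by CIP, C9 S) | O=C[C@@H]1[C@](C)(CC[C@@]1(O[Si](CC)(CC)CC)C(C)C)C[C@H](O[Si](C)(C)C(C)(C)C)C(=C)C[Si](C)(C)C | intermediate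
24 | trans-fused bicyclic alcohol: free 6-OH, 8-methylene, 9-OSi(tBu)Me2, 4-OSiEt3 (1R,4R,5S,6S,9S) | C=C1C[C@H](O)[C@@H]2[C@](C)(CC[C@@]2(O[Si](CC)(CC)CC)C(C)C)C[C@@H]1O[Si](C)(C)C(C)(C)C | intermediate
25 | vanillic acid | COc1cc(C(=O)O)ccc1O | starting material
26 | tert-butyldimethylsilyl 4-(tert-butyldimethylsilyloxy)-3-methoxybenzoate, formed in the flask | COc1cc(C(=O)O[Si](C)(C)C(C)(C)C)ccc1O[Si](C)(C)C(C)(C)C | intermediate
27 | 4-(tert-butyldimethylsilyloxy)-3-methoxybenzoic acid | COc1cc(C(=O)O)ccc1O[Si](C)(C)C(C)(C)C | intermediate
28 | tris-silylated target: 6-O-[4-(tert-butyldimethylsilyloxy)-3-methoxybenzoyl], 9-OSi(tBu)Me2, 4-OSiEt3 (1R,4R,5S,6S,9S) | C=C1C[C@H](OC(=O)c2ccc(O[Si](C)(C)C(C)(C)C)c(OC)c2)[C@@H]2[C@](C)(CC[C@@]2(O[Si](CC)(CC)CC)C(C)C)C[C@@H]1O[Si](C)(C)C(C)(C)C | intermediate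
29 | CNP0330487.1: 6-O-vanilloyl 4,9-diol with 8-methylene (1R,4R,5S,6S,9S) | C=C1C[C@H](OC(=O)c2ccc(O)c(OC)c2)[C@@H]2[C@](C)(CC[C@@]2(O)C(C)C)C[C@@H]1O | target

Total step count: 18.
Longest linear sequence: 17 steps (steps 1–15, 17 and 18); step 16 is a one-step side branch.

Steps most likely to fail

Step 7. In the chair with axial bromide the C6 alkoxide may close onto C5 to an epoxy ether, methoxide may displace bromide directly, or the silyl group may move from the C4 oxygen to the C6 alkoxide, each faster than C4 migrates. The fallback forms the same C4–C5 bond by a Wolff ring contraction (carbene and ketene chemistry instead of halide displacement). It sets out from ketone 9: LiN(SiMe3)2 followed by CF3CO2CH2CF3 (THF, −78 °C) should give the 5-trifluoroacetyl ketone F1, and deacylative Regitz diazo transfer (MsN3, Et3N, MeCN, rt) the 5-diazo ketone F2. Irradiation in MeOH (Pyrex filter, rt) expels nitrogen, C4 shifts from C6 to the carbene carbon C5, and methanol adds to the ketene; after equilibration of C5 with NaOMe in MeOH the methyl ester is 13, where the route is rejoined.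

Step 15. Under the Lewis acid, protodesilylation of the allylsilane or ionisation at the allylic C9 silyl ether may outrun the slow addition to the doubly neopentylic aldehyde, and the open transition state may give poor facial selectivity at C6. The fallback closes the same C6–C7 bond by a chromium-mediated allylation of Nozaki–Hiyama type through a closed six-membered transition state. It sets out from aldehyde 23: NBS (CH2Cl2, −78 °C) should convert the allylsilane by bromodesilylation with allylic transposition into the allylic bromide F3, and CrCl2 (divalent chromium; THF, rt, high dilution) should turn it into the allylchromium species, which adds to the C6 aldehyde and returns to the route at 24.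

Step 5. The 1,4-induction rests on the conformational preference of isopropyl over silyloxy at C4 and may give insufficient facial bias, and TiCl4 may strip the silyl ether. The fallback replaces it by 1,2-induction relayed through a sigmatropic shift. It sets out from enone 7: allylmagnesium bromide CH2=CHCH2MgBr (THF, −78 °C) should add to the C6 ketone anti to the adjacent pseudo-axial silyloxy group to give the tertiary dienol F4. KH with 18-crown-6 (THF, 0 °C to rt) then triggers an anionic oxy-Cope rearrangement that carries the allyl group suprafacially from C6 to C1, and protonation of the enolate returns to the route at 9.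

Further compounds
F1 | step 7 | 3-allyl-6-isopropyl-3-methyl-2-(trifluoroacetyl)-6-(triethylsilyloxy)cyclohexan-1-one (C1 R, C4 R; C5 enolised or either configuration) | O=C(C1C(=O)[C@](O[Si](CC)(CC)CC)(C(C)C)CC[C@]1(C)CC=C)C(F)(F)F
F2 | step 7 | 3-allyl-2-diazo-6-isopropyl-3-methyl-6-(triethylsilyloxy)cyclohexan-1-one (C1 R, C4 R) | [N-]=[N+]=C1C(=O)[C@](O[Si](CC)(CC)CC)(C(C)C)CC[C@]1(C)CC=C
F3 | step 15 | C6 aldehyde with a C10H2–C9H(OSi(tBu)Me2)–C8(=CH2)–CH2Br side chain on C1 (configuration as in 23) | O=C[C@@H]1[C@](C)(CC[C@@]1(O[Si](CC)(CC)CC)C(C)C)C[C@H](O[Si](C)(C)C(C)(C)C)C(=C)CBr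
F4 | step 5 | 1-allyl-6-isopropyl-3-methyl-6-(triethylsilyloxy)cyclohex-2-en-1-ol (allyl on C6 trans to the C4 silyloxy group; C4 R, C6 R) | CC1=C[C@](O)(CC=C)[C@](O[Si](CC)(CC)CC)(C(C)C)CC1
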